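**Plan**
1. Retrosynthesis (drimane numbering): the C6–O ester bond is cut first, which removes the octatrienoyl chain. The oxygens at C12, C6 and C9 are then taken off and C11 is lowered to CH2OH, leading back to (−)-drimenol. Last, C4–C5 and C9–C10 are cut, which opens rings A and B to an acyclic C15 chain.
2. Enabling feature: rings A and B are trans-fused and carry the C4 gem-dimethyl group, H-5, the angular C10 methyl, the one-carbon branch C11 on C9, and C12 on the C7=C8 alkene. This is the pattern of an all-E farnesyl unit folded head to tail, so one proton-triggered cation–olefin cascade can build both rings.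
3. Forward: farnesol → diphosphate → enzymatic bicyclisation (ring A, then ring B, in one operation) → C11 tert-butyl ester → 9α-OH → C6 ketone → 6β-OH → C12 aldehyde → trienoyl ester at O6 → free acid.
4. Stereochemistry: C5 and C10 (and the relay centre C9) come from the enzyme-held chair–chair fold. The 9α-hydroxyl comes from attack on the C9 dienolate anti to the C10 methyl. The 6β-oxygen comes from hydride delivery to the α face of the 6-ketone. The triene geometry is bought with the acid.

Key step: step 3

Remark: farnesyl diphosphate is drawn as the free acid but is made, stored and used as its ammonium salt. The cyclase is a recombinant enzyme used as a catalyst, and its expression is not counted as a step.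

**Step 1**
Reactants: 1 (2E,6E)-farnesol
Product: 2 (2E,6E)-farnesyl bromide
Conditions: PBr3 (0.4 equiv), Et2O, 0 °C, dark; used crude
Reagents that add atoms: phosphorus tribromide, BrP(Br)Br
Why: Bromination of the primary allylic alcohol through its phosphite ester (SN2 at C1) should proceed at 0 °C without allylic transposition or E/Z isomerisation of the 2,3-alkene; no stereocentre is formed.

**Step 2**
Reactants: 2 (2E,6E)-farnesyl bromide
Product: 3 (2E,6E)-farnesyl diphosphate
Conditions: (Bu4N)3HP2O7 (2 equiv), MeCN, rt; then sulfonic acid resin (NH4+ form), aq. NH4HCO3/iPrOH; cellulose chromatography; lyophilisation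
Reagents that add atoms: tris(tetrabutylammonium) hydrogen diphosphate, CCCC[N+](CCCC)(CCCC)CCCC.CCCC[N+](CCCC)(CCCC)CCCC.CCCC[N+](CCCC)(CCCC)CCCC.OP(=O)([O-])OP(=O)([O-])[O-]
Why: SN2 displacement of the primary allylic bromide by the diphosphate anion in a dipolar aprotic solvent is the standard route to allylic diphosphates and keeps the E geometry; cation exchange gives the water-soluble ammonium salt the enzyme needs, the remaining tetrabutylammonium ions staying on the resin.

**Step 3**
Reactants: 3 (2E,6E)-farnesyl diphosphate
Product: 6 (−)-drimenol, via drimenyl diphosphate 4 (not isolated), via drimenyl phosphate 5 (not isolated)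
Conditions: recombinant bifunctional drimenol synthase (protonation-initiated cyclase domain fused to a phosphatase domain), HEPES buffer pH 7.5, MgCl2 (10 mM), dithiothreitol, 30 °C, dodecane overlay
Reagents that add atoms: none
Why: The acidic aspartate of the cyclase domain protonates C3 of the distal alkene of 3, the tertiary C4 cation is attacked by the central alkene (C4–C5), the new tertiary C10 cation by the allylic alkene (C9–C10), an active-site base removes H7 to give 4, and the phosphatase domain then hydrolyses the two P–O bonds in turn (4 → 5 → 6), so that O11 is the oxygen of the substrate. This is the native reaction of drimenol synthases and belongs to the protonation-initiated head-to-tail polyene cyclisations of terpene cyclases, as also run by squalene–hopene cyclases. Ring A closes 6-endo-trig onto the central alkene and ring B closes 6-endo-trig onto the allylic alkene, each through a chair. C5 and C10 arise by anti addition across the central E alkene, which makes the ring fusion trans; C9 arises by anti addition across the E-configured allylic alkene, which puts C11 equatorial (β); the handedness of the chair–chair fold, and hence the absolute configuration of all three centres, is imposed by the chiral enzyme pocket. The step needs Markovnikov 6-endo closure twice and loss of H7 instead of H9 or a C12 hydrogen: the methyl branches of the all-E chain make both cations tertiary and its diphosphate head anchors the chain at the Mg2+ site, while the placement of the enzymatic base fixes the C7=C8 alkene.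

**Step 4**
Reactants: 6 (−)-drimenol
Product: 7 drimenal (drim-7-en-11-al)
Conditions: Dess–Martin periodinane (1.3 equiv), NaHCO3 (4 equiv), CH2Cl2, 0 °C → rt
Reagents that add atoms: none
Why: Dess–Martin oxidation under bicarbonate buffering should stop at the aldehyde and keep the β,γ-alkene out of conjugation, and C9 keeps its configuration under these non-enolising conditions.

**Step 5**
Reactants: 7 drimenal
Product: 8 drim-7-en-11-oic acid
Conditions: NaClO2 (3 equiv), NaH2PO4 (4 equiv), 2-methyl-2-butene (20 equiv), tBuOH/H2O, 0 °C → rt
Reagents that add atoms: sodium chlorite, [Na+].[O-]Cl=O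
Why: Pinnick (chlorite) oxidation converts the hindered aldehyde to the acid under weakly acidic conditions without enolisation, the excess 2-methyl-2-butene taking up the hypochlorous acid that would otherwise add to the C7=C8 alkene.

**Step 6**
Reactants: 8 drim-7-en-11-oic acid
Product: 9 tert-butyl drim-7-en-11-oate
Conditions: Cl3CC(=NH)OtBu (3 equiv), CH2Cl2/cyclohexane, rt
Reagents that add atoms: tert-butyl 2,2,2-trichloroacetimidate, CC(C)(C)OC(=N)C(Cl)(Cl)Cl
Why: Esterification by O-alkylation with the trichloroacetimidate (acid-promoted transfer of a tert-butyl cation to the carboxylate) does not require attack at the hindered C11 carbonyl, and the tert-butyl ester is chosen because it tolerates base, peroxide, hydride and selenium dioxide and is later removed by acid without touching the trienoate.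

**Step 7**
Reactants: 9 tert-butyl drim-7-en-11-oate
Product: 11 tert-butyl 9α-hydroxydrim-7-en-11-oate, via potassium dienolate 10 (not isolated)
Conditions: KN(SiMe3)2 (1.3 equiv), THF, −78 °C; then 2-(phenylsulfonyl)-3-phenyloxaziridine (1.5 equiv), −78 °C; AcOH quench
Reagents that add atoms: 2-(phenylsulfonyl)-3-phenyloxaziridine, O=S(=O)(c1ccccc1)N1OC1c1ccccc1
Why: Deprotonation of the axial, allylic H9 gives the extended ester enolate 10, whose α-carbon is oxygenated by the N-sulfonyloxaziridine (Davis enolate hydroxylation) on the α face anti to the axial C10 methyl, so the hydroxyl becomes 9α and the ester stays β, as in the 9α-hydroxylation of related drim-7-ene carbonyl compounds.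

**Step 8**
Reactants: 11 tert-butyl 9α-hydroxydrim-7-en-11-oate
Product: 13 tert-butyl 9α-hydroxy-6-oxodrim-7-en-11-oate, via C6 tert-butyl peroxide 12 (not isolated)
Conditions: Rh2(cap)4 (cap = caprolactamate, C6H10NO; 1 mol %), tBuOOH (70% in water, 6 equiv), 1,2-dichloroethane, 40 °C
Reagents that add atoms: tert-butyl hydroperoxide, CC(C)(C)OO
Why: Allylic oxidation by tert-butylperoxyl radicals generated with the dirhodium carboxamidate should abstract the axial hydrogen of the ring methylene C6, the only secondary allylic position, and the mixed peroxide 12 collapses to the enone (Kornblum–DeLaMare-type fragmentation); a chromium trioxide reagent is avoided because it could engage the free tertiary allylic C9 hydroxyl in an oxidative 1,3-transposition.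

**Step 9**
Reactants: 13 tert-butyl 9α-hydroxy-6-oxodrim-7-en-11-oate
Product: 14 tert-butyl 6β,9α-dihydroxydrim-7-en-11-oate
Conditions: NaBH4 (1.5 equiv), CeCl3·7H2O (1.2 equiv), MeOH, −40 °C
Reagents that add atoms: none
Why: Luche reduction gives clean 1,2-addition, and hydride approaches C6 from the α face because the β face is screened by the axial C10 methyl and the 4β-methyl, which sets the axial 6β-hydroxyl as known for 6-oxo-drimanes and 6-oxo-steroids.

**Step 10**
Reactants: 14 tert-butyl 6β,9α-dihydroxydrim-7-en-11-oate
Product: 16 tert-butyl 6β,9α-dihydroxy-12-oxodrim-7-en-11-oate, via C12 allylic alcohol 15 (not isolated)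
Conditions: SeO2 (2.2 equiv), 1,4-dioxane, 80 °C
Reagents that add atoms: selenium dioxide, O=[Se]=O
Why: Riley oxidation (ene reaction of selenium dioxide at C7, then 2,3-sigmatropic shift) functionalises an allylic C–H on the more substituted alkene terminus C8, where C9 has no hydrogen and only the C12 methyl remains, and the primary allylic alcohol 15 is oxidised on to the enal in the same pot, after which the electron-poor alkene resists further attack; no stereocentre is formed.

**Step 11**
Reactants: 16 tert-butyl 6β,9α-dihydroxy-12-oxodrim-7-en-11-oate; 17 (2E,4E,6E)-octa-2,4,6-trienoic acid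
Product: 19 ustusoic acid B tert-butyl ester, via mixed anhydride 18 (not isolated)
Conditions: 17 (1.5 equiv), 2,4,6-Cl3C6H2COCl (1.5 equiv), Et3N (3 equiv), toluene, rt; then 16, DMAP (2 equiv), toluene, rt → 50 °C, dark
Reagents that add atoms: none
Why: Yamaguchi esterification through mixed anhydride 18 and the DMAP-derived acylpyridinium acylates the secondary allylic 6β-hydroxyl with retention at C6, while the tertiary 9α-hydroxyl, flanked by the quaternary C10 and the ester, is too hindered to react and the aldehyde is inert.

**Step 12**
Reactants: 19 ustusoic acid B tert-butyl ester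
Product: 20 ustusoic acid B
Conditions: CF3CO2H/CH2Cl2 (1:4), 0 °C → rt; toluene azeotrope
Reagents that add atoms: none
Why: Acidolysis of the tert-butyl ester by alkyl–oxygen cleavage (loss of isobutene) frees the C11 acid under conditions that spare the trienoate, since its allylic C6–O bond cannot ionise next to the electron-poor enal and C9 carries two electron-withdrawing groups; no stereocentre is touched.

**Compound list**
1 | (2E,6E)-farnesol | CC(C)=CCC/C(C)=C/CC/C(C)=C/CO | starting material
2 | (2E,6E)-farnesyl bromide | CC(C)=CCC/C(C)=C/CC/C(C)=C/CBr | intermediate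
3 | (2E,6E)-farnesyl diphosphate (drawn as free acid, handled as ammonium salt) | CC(C)=CCC/C(C)=C/CC/C(C)=C/COP(=O)(O)OP(=O)(O)O | intermediate
4 | drimenyl diphosphate (drim-7-en-11-yl diphosphate; 5α-H, 9α-H, 10β-CH3; enzyme-bound, formed in situ) | C1C=C(C)[C@H](COP(=O)(O)OP(=O)(O)O)[C@@]2(C)CCCC(C)(C)[C@H]12 | intermediate
5 | drimenyl phosphate (drim-7-en-11-yl phosphate; formed in situ) | C1C=C(C)[C@H](COP(=O)(O)O)[C@@]2(C)CCCC(C)(C)[C@H]12 | intermediate
6 | (−)-drimenol, (5S,9S,10S)-drim-7-en-11-ol (trans-decalin, 5α-H, 10β-CH3, 9β-CH2OH, C7=C8 with CH3 on C8) | C1C=C(C)[C@H](CO)[C@@]2(C)CCCC(C)(C)[C@H]12 | intermediate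
7 | drimenal, drim-7-en-11-al (9β-CHO) | C1C=C(C)[C@H](C=O)[C@@]2(C)CCCC(C)(C)[C@H]12 | intermediate
8 | drim-7-en-11-oic acid (9β-CO2H) | C1C=C(C)[C@H](C(=O)O)[C@@]2(C)CCCC(C)(C)[C@H]12 | intermediate
9 | tert-butyl drim-7-en-11-oate | C1C=C(C)[C@H](C(=O)OC(C)(C)C)[C@@]2(C)CCCC(C)(C)[C@H]12 | intermediate
10 | potassium dienolate of 9 (C9=C11 enolate conjugated with C7=C8; formed in situ) | C1C=C(C)C(=C([O-])OC(C)(C)C)[C@@]2(C)CCCC(C)(C)[C@H]12.[K+] | intermediate
11 | tert-butyl 9α-hydroxydrim-7-en-11-oate | C1C=C(C)[C@](O)(C(=O)OC(C)(C)C)[C@@]2(C)CCCC(C)(C)[C@H]12 | intermediate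
12 | tert-butyl 6-(tert-butylperoxy)-9α-hydroxydrim-7-en-11-oate (C6 configuration not defined; formed in situ) | CC(C)(C)OOC1C=C(C)[C@](O)(C(=O)OC(C)(C)C)[C@@]2(C)CCCC(C)(C)[C@H]12 | intermediate
13 | tert-butyl 9α-hydroxy-6-oxodrim-7-en-11-oate | O=C1C=C(C)[C@](O)(C(=O)OC(C)(C)C)[C@@]2(C)CCCC(C)(C)[C@H]12 | intermediate
14 | tert-butyl 6β,9α-dihydroxydrim-7-en-11-oate | O[C@@H]1C=C(C)[C@](O)(C(=O)OC(C)(C)C)[C@@]2(C)CCCC(C)(C)[C@H]12 | intermediate
15 | tert-butyl 6β,9α,12-trihydroxydrim-7-en-11-oate (formed in situ) | O[C@@H]1C=C(CO)[C@](O)(C(=O)OC(C)(C)C)[C@@]2(C)CCCC(C)(C)[C@H]12 | intermediate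
16 | tert-butyl 6β,9α-dihydroxy-12-oxodrim-7-en-11-oate | O[C@@H]1C=C(C=O)[C@](O)(C(=O)OC(C)(C)C)[C@@]2(C)CCCC(C)(C)[C@H]12 | intermediate
17 | (2E,4E,6E)-octa-2,4,6-trienoic acid | C/C=C/C=C/C=C/C(=O)O | starting material
18 | (2E,4E,6E)-octa-2,4,6-trienoic 2,4,6-trichlorobenzoic anhydride (formed in situ) | C/C=C/C=C/C=C/C(=O)OC(=O)c1c(Cl)cc(Cl)cc1Cl | intermediate
19 | ustusoic acid B tert-butyl ester, tert-butyl 9α-hydroxy-6β-[(2E,4E,6E)-octa-2,4,6-trienoyloxy]-12-oxodrim-7-en-11-oate | C/C=C/C=C/C=C/C(=O)O[C@@H]1C=C(C=O)[C@](O)(C(=O)OC(C)(C)C)[C@@]2(C)CCCC(C)(C)[C@H]12 | intermediate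
20 | ustusoic acid B, 9α-hydroxy-6β-[(2E,4E,6E)-octa-2,4,6-trienoyloxy]-12-oxodrim-7-en-11-oic acid | C/C=C/C=C/C=C/C(=O)O[C@@H]1C=C(C=O)[C@](O)(C(=O)O)[C@@]2(C)CCCC(C)(C)[C@H]12 | target

**Step count**
Total step count: 12. Longest linear sequence: 12 steps (1 → 20); acid 17 is purchased and enters in step 11.

**Steps most likely to fail**

Step 3. The cyclase may turn over slowly or be inhibited by its product at preparative loading. The phosphatase domain may also hydrolyse the diphosphate before cyclisation, returning farnesol, and proton loss at the wrong site would give alkene isomers. The fallback sets out from farnesol 1 and comes back at drimenol 6. Farnesol itself is incubated with a recombinant squalene–hopene cyclase (wild type from Alicyclobacillus acidocaldarius or an engineered variant) in citrate buffer pH 6 with a detergent or cyclodextrin at 30–50 °C. This enzyme protonates the distal alkene of the free alcohol and forms the same C4–C5 and C9–C10 bonds in the same fold. Steps 1 and 2 then fall away and no new compound arises (entry F0).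

Step 8. Hydrogen abstraction at the C12 methyl may compete with abstraction at C6, the allyl radical may be trapped at C8, and the enone may be oxidised further. The fallback sets out from 11 and comes back at 13. The tertiary hydroxyl is first capped with Et3SiOTf and 2,6-lutidine in CH2Cl2 to give tert-butyl 9α-(triethylsilyloxy)drim-7-en-11-oate F1. With the tertiary allylic alcohol masked, oxidative transposition is blocked, and the stoichiometric chromium reagent long used for ring allylic oxidation of drim-7-enes and 7-ene sterols can be applied (CrO3·3,5-dimethylpyrazole, CH2Cl2, −20 °C). This should give tert-butyl 6-oxo-9α-(triethylsilyloxy)drim-7-en-11-oate F2. Desilylation with Bu4NF buffered with AcOH in THF then releases 13.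

Step 11. Acyl transfer to the axial 6β-hydroxyl, which is screened by two 1,3-diaxial methyl groups, may be slow. The activated trienoyl species could then isomerise at its 2,3-alkene or decompose under DMAP before it is consumed. The fallback sets out from 16 and comes back at 19, and it builds the chain on the ester instead of transferring it whole. Alcohol 16 is esterified with 2-(diethoxyphosphoryl)acetic acid and dicyclohexylcarbodiimide in CH2Cl2. This acylation runs through a small, linear phosphoryl ketene and is therefore far less sensitive to hindrance. It gives tert-butyl 6β-[2-(diethoxyphosphoryl)acetoxy]-9α-hydroxy-12-oxodrim-7-en-11-oate F3. Horner–Wadsworth–Emmons olefination of F3 with an excess of commercial (2E,4E)-hexa-2,4-dienal (LiCl, iPr2NEt, MeCN, rt) then forms the 2,3-alkene E-selectively and delivers 19. The unhindered dienal should outcompete the hindered C12 enal for the phosphonate anion.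

**Further compounds**
F0 | step 3 | none | none
F1 | step 8 | tert-butyl 9α-(triethylsilyloxy)drim-7-en-11-oate | C1C=C(C)[C@](O[Si](CC)(CC)CC)(C(=O)OC(C)(C)C)[C@@]2(C)CCCC(C)(C)[C@H]12
F2 | step 8 | tert-butyl 6-oxo-9α-(triethylsilyloxy)drim-7-en-11-oate | O=C1C=C(C)[C@](O[Si](CC)(CC)CC)(C(=O)OC(C)(C)C)[C@@]2(C)CCCC(C)(C)[C@H]12
F3 | step 11 | tert-butyl 6β-[2-(diethoxyphosphoryl)acetoxy]-9α-hydroxy-12-oxodrim-7-en-11-oate | CCOP(=O)(OCC)CC(=O)O[C@@H]1C=C(C=O)[C@](O)(C(=O)OC(C)(C)C)[C@@]2(C)CCCC(C)(C)[C@H]12
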